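**Retrosynthetic overview**
1. Target ⇐ its penta-O-benzyl ether by one global hydrogenolysis; the route closes no ring, since all four benzene rings are bought intact.
2. Key disconnection: the bond between the ring-A arene carbon (para to the diaryl-ether oxygen, meta to OMe) and its benzylic CH2, together with the twin bond on ring B, made in one pot by twofold Heck arylation with redox relay of a 1-arylallyl alcohol by a bromo-iodo diaryl ether.
3. Enabling feature: both rings of the diaryl ether carry the same arm, Ar–CH2–CH2–C(=O)–(2,4-dihydroxyphenyl); this β-aryl ketone is the retron of a Heck arylation of an allylic alcohol whose carbinol carbon becomes the carbonyl.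
4. Order within the key step: the ring-B C–I bond reacts first, so the last bond formed joins the ring-A C–Br carbon of the ring-B-armed bromo ketone to the terminal CH2 of a second C9 unit.
5. Diaryl ether core ⇐ SNAr of 4-bromo-2-methoxyphenol on 2-fluoro-4-iodobenzaldehyde, Dakin-type oxidation, benzylation; allylic alcohol ⇐ 2,4-bis(benzyloxy)benzaldehyde + vinyl Grignard.

Key step: step 5

Remark: the target has no stereogenic element, so it is one achiral compound and the route needs no stereocontrol.

**Route**

Step 1
Reactants: 1 4-bromo-2-methoxyphenol; 2 2-fluoro-4-iodobenzaldehyde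
Product: 3 2-(4-bromo-2-methoxyphenoxy)-4-iodobenzaldehyde
Conditions: K2CO3, DMF, 90 °C
Reagents that add atoms: none
Why: SNAr (addition–elimination): the phenoxide of 1 should displace the fluoride activated by the ortho formyl group, while the C–I and C–Br bonds, poor nucleofuges in this mechanism, stay untouched.

Step 2
Reactants: 3 2-(4-bromo-2-methoxyphenoxy)-4-iodobenzaldehyde
Product: 5 2-(4-bromo-2-methoxyphenoxy)-4-iodophenol, via aryl formate 4 (not isolated)
Conditions: mCPBA, CH2Cl2, 0 °C to rt; aq NaHCO3 wash; then K2CO3 (cat.), MeOH, rt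
Reagents that add atoms: mCPBA, OOC(=O)c1cccc(Cl)c1
Why: Baeyer–Villiger (Dakin-type) oxidation of an electron-rich benzaldehyde: the ortho aryloxy donor should make the aryl group migrate in the Criegee intermediate to give formate 4, which mild methanolysis cleaves to the phenol, and without added strong acid the peracid should spare the aryl iodide.

Step 3
Reactants: 5 2-(4-bromo-2-methoxyphenoxy)-4-iodophenol
Product: 6 1-(benzyloxy)-2-(4-bromo-2-methoxyphenoxy)-4-iodobenzene
Conditions: BnBr, K2CO3, DMF, rt
Reagents that add atoms: benzyl bromide, BrCc1ccccc1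
Why: Williamson ether synthesis; the benzyl group prevents a phenoxide para to iodine from slowing oxidative addition in step 5 and is the same group as on the other fragment, so one final operation removes all.

Step 4
Reactants: 7 2,4-bis(benzyloxy)benzaldehyde
Product: 8 rac-1-[2,4-bis(benzyloxy)phenyl]prop-2-en-1-ol
Conditions: CH2=CHMgBr, THF, 0 °C; then aq NH4Cl
Reagents that add atoms: vinylmagnesium bromide, C=C[Mg]Br
Why: Grignard 1,2-addition to the aldehyde; the carbinol centre is made as a racemate on purpose because step 5 turns this carbon into the ketone, and the acid-sensitive electron-rich allylic alcohol is kept neutral to basic and used directly.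

Step 5
Reactants: 6 1-(benzyloxy)-2-(4-bromo-2-methoxyphenoxy)-4-iodobenzene; 8 rac-1-[2,4-bis(benzyloxy)phenyl]prop-2-en-1-ol (3 equiv, in two portions)
Product: 10 penta-O-benzylverbenachalcone, via mono-arylated bromo ketone 9 (not isolated)
Conditions: Pd(OAc)2 (10 mol %), P(o-tol)3 (20 mol %), n-Bu4NCl, NaHCO3, DMF, 60 °C then 110 °C
Reagents that add atoms: none
Why: Each arm should arise by a Heck arylation of the allylic alcohol with redox relay: oxidative addition of Pd(0) into the aryl halide, syn-carbopalladation of the terminal alkene of 8 with the aryl group going to the unsubstituted CH2, β-hydride elimination of the carbinol C–H to a Pd-bound enol, and tautomerisation to the ketone, so that the aryl–CH2 bond and the carbonyl form together without oxidant or reductant. The closest known reaction type is the Heck arylation of secondary allylic alcohols under Jeffery-type conditions to give β-aryl ketones, established for 1-arylprop-2-en-1-ols (dihydrochalcones) and for electron-rich aryl bromides. No ring is closed and no stereocentre is created; the carbinol stereocentre of racemic 8 is erased on conversion to the ketone. Site order is secured by the halogens: the ring-B C–I bond (para to OBn) should react at 60 °C to give bromo ketone 9, and only on heating should the ring-A C–Br bond (para to the diaryl-ether oxygen, meta to OMe) react, so that the last bond formed joins that aryl carbon of 9 to the terminal CH2 of a second molecule of 8. Insertion regioselectivity is steric (terminal carbon of a monosubstituted alkene), elimination towards the carbinol is favoured by the hydridic C–H next to oxygen and by the chloride/bicarbonate medium, the basic conditions keep the ionisable benzylic alcohol intact, and the excess of 8 compensates for its Pd–H isomerisation to the propiophenone.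

Step 6
Reactants: 10 penta-O-benzylverbenachalcone
Product: 11 verbenachalcone
Conditions: H2 (1 atm), 10% Pd/C, EtOAc–MeOH, rt
Reagents that add atoms: none
Why: Catalytic hydrogenolysis (O-debenzylation) of the five benzyl ethers; the electron-rich 2-hydroxyaryl ketones, the diaryl ether and the methyl ether should survive neutral conditions at 1 atm.

**Compound list**
1 | 4-bromo-2-methoxyphenol | COc1cc(Br)ccc1O | starting material
2 | 2-fluoro-4-iodobenzaldehyde | O=Cc1ccc(I)cc1F | starting material
3 | 2-(4-bromo-2-methoxyphenoxy)-4-iodobenzaldehyde | COc1cc(Br)ccc1Oc1cc(I)ccc1C=O | intermediate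
4 | 2-(4-bromo-2-methoxyphenoxy)-4-iodophenyl formate | COc1cc(Br)ccc1Oc1cc(I)ccc1OC=O | intermediate
5 | 2-(4-bromo-2-methoxyphenoxy)-4-iodophenol | COc1cc(Br)ccc1Oc1cc(I)ccc1O | intermediate
6 | 1-(benzyloxy)-2-(4-bromo-2-methoxyphenoxy)-4-iodobenzene | COc1cc(Br)ccc1Oc1cc(I)ccc1OCc1ccccc1 | intermediate
7 | 2,4-bis(benzyloxy)benzaldehyde | O=Cc1ccc(OCc2ccccc2)cc1OCc1ccccc1 | starting material
8 | rac-1-[2,4-bis(benzyloxy)phenyl]prop-2-en-1-ol | C=CC(O)c1ccc(OCc2ccccc2)cc1OCc1ccccc1 | intermediate
9 | 3-[4-(benzyloxy)-3-(4-bromo-2-methoxyphenoxy)phenyl]-1-[2,4-bis(benzyloxy)phenyl]propan-1-one | COc1cc(Br)ccc1Oc1cc(CCC(=O)c2ccc(OCc3ccccc3)cc2OCc2ccccc2)ccc1OCc1ccccc1 | intermediate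
10 | penta-O-benzylverbenachalcone, 3-[4-(benzyloxy)-3-{4-[3-(2,4-bis(benzyloxy)phenyl)-3-oxopropyl]-2-methoxyphenoxy}phenyl]-1-[2,4-bis(benzyloxy)phenyl]propan-1-one | COc1cc(CCC(=O)c2ccc(OCc3ccccc3)cc2OCc2ccccc2)ccc1Oc1cc(CCC(=O)c2ccc(OCc3ccccc3)cc2OCc2ccccc2)ccc1OCc1ccccc1 | intermediate
11 | verbenachalcone, 1-(2,4-dihydroxyphenyl)-3-[3-{4-[3-(2,4-dihydroxyphenyl)-3-oxopropyl]-2-methoxyphenoxy}-4-hydroxyphenyl]propan-1-one | COc1cc(CCC(=O)c2ccc(O)cc2O)ccc1Oc1cc(CCC(=O)c2ccc(O)cc2O)ccc1O | target

**Summary**
Total step count: 6. Longest linear sequence: 5 steps (steps 1, 2, 3, 5, 6).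

Steps most likely to fail:

Step 5. The sequence may stall after the first arylation because oxidative addition into the electron-rich C–Br bond is slow. β-Hydride elimination may also go away from the carbinol, and Pd–H may isomerise the allylic alcohol before it couples. The fallback sets out from 6 and comes back at 10. Twofold Miyaura borylation of 6 (B2pin2, Pd(dppf)Cl2, KOAc, dioxane, 90 °C) should give 2-{4-(benzyloxy)-3-[2-methoxy-4-(4,4,5,5-tetramethyl-1,3,2-dioxaborolan-2-yl)phenoxy]phenyl}-4,4,5,5-tetramethyl-1,3,2-dioxaborolane F1. MnO2 oxidation of 8 (CH2Cl2, rt) should give 1-[2,4-bis(benzyloxy)phenyl]prop-2-en-1-one F2. Rhodium-catalysed twofold 1,4-addition (Hayashi–Miyaura; [Rh(cod)OH]2, dioxane–H2O, 50 °C) of F1 to F2 should then form the same two aryl–CH2 bonds and give 10, with no β-hydride elimination to steer.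

Step 2. The peracid may oxidise at iodine, or hydride may migrate in place of aryl and lead to the carboxylic acid. The fallback sets out from 1 and comes back at 5, and introduces iodine only after the peracid step. SNAr of 1 with 2-fluorobenzaldehyde (O=Cc1ccccc1F; K2CO3, DMF, 100 °C) should give 2-(4-bromo-2-methoxyphenoxy)benzaldehyde F3. Baeyer–Villiger oxidation (mCPBA, CH2Cl2) via 2-(4-bromo-2-methoxyphenoxy)phenyl formate F4 and methanolysis should give 2-(4-bromo-2-methoxyphenoxy)phenol F5. Electrophilic iodination (NIS, cat. TsOH, MeCN, 0 °C) para to the free hydroxyl should then give 5; the other ring is deactivated by bromine and has no free OH.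

Step 6. The aryl ketones may be over-reduced, or cleavage of the benzyl ethers ortho to the carbonyl may stay incomplete. The fallback sets out from 10 and comes back at 11. It is a non-reductive debenzylation with BCl3 and pentamethylbenzene as benzyl-cation scavenger (CH2Cl2, −78 °C), which cannot reduce the ketones and should leave the non-chelated aryl methyl ether. No new compound is made (F0).

**Further compounds**
F1 | step 5 | 2-{4-(benzyloxy)-3-[2-methoxy-4-(4,4,5,5-tetramethyl-1,3,2-dioxaborolan-2-yl)phenoxy]phenyl}-4,4,5,5-tetramethyl-1,3,2-dioxaborolane | COc1cc(B2OC(C)(C)C(C)(C)O2)ccc1Oc1cc(B2OC(C)(C)C(C)(C)O2)ccc1OCc1ccccc1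
F2 | step 5 | 1-[2,4-bis(benzyloxy)phenyl]prop-2-en-1-one | C=CC(=O)c1ccc(OCc2ccccc2)cc1OCc1ccccc1
F3 | step 2 | 2-(4-bromo-2-methoxyphenoxy)benzaldehyde | COc1cc(Br)ccc1Oc1ccccc1C=O
F4 | step 2 | 2-(4-bromo-2-methoxyphenoxy)phenyl formate | COc1cc(Br)ccc1Oc1ccccc1OC=O
F5 | step 2 | 2-(4-bromo-2-methoxyphenoxy)phenol | COc1cc(Br)ccc1Oc1ccccc1O
F0 | step 6 | none | none
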